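A direct plan would make ring A last, from a polyketide-like chain: it would alkylate the methyl group of 4-methoxy-6-methylpyran-2-one A1 with prenyl bromide A2, epoxidise the new alkene by the Shi method to the epoxy pyranone A3, and open the lactone with methoxide to the epoxy keto ester A4.
In one flask it would then C-acylate A4 with 4-acetoxycinnamoyl chloride A5, let a diketonate oxygen open the epoxide to an oxolane, and close the benzene ring by a Dieckmann condensation.
Its weakest step would be this last one-flask acylation, epoxide opening and aromatisation: C- against O-acylation, the site of acylation, O- against C-attack on the epoxide and the enol-ether geometry needed for ring closure would all be left to chance, in hot methoxide that can add to the enone, and on all of the advanced material at once.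
Second would be the early asymmetric epoxidation: the only stereocentre would sit in a base-labile epoxide that has to survive methoxide, a lithium amide and hot methoxide again, with no later point at which its purity could be raised.
Third would be the methoxide opening of the pyranone: after two steps that add only five carbons it would spend another to undo a ring, and the keto ester could close back to the lactone on acidification.

Plan of the new route
The retrosynthesis cuts, in this order, the enone Cα=Cβ bond (aldol condensation), the two C–H bonds at C-2 and C-3 of the dihydrofuran (back to a flat benzofuran), the O-1–C-2 and C-3–C-3a bonds (annulation of an alkyne onto an ortho-iodophenol) and the C-3a–I bond.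
Ring A is bought complete, with its three oxygens and the acetyl group; the five-membered ring arises second, as the furan of an achiral benzofuran, and becomes the dihydrofuran of the core only in the key step; the enone and ring B come last.
The feature that allows this: the only stereocentre, C-2, is a CH between O-1 and the C-3 methylene and carries an achiral CMe2OH group, so C-2–C-3 is the dihydro form of a benzofuran C2=C3 bond and addition of H2 to one face of that bond sets all the stereochemistry; the five-carbon unit with its tertiary alcohol is one commercial alkyne.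
Which oxygen closes the furan is fixed beforehand, because only the chelated 2-OH is free next to the iodine, so ring A never has to be closed; no epoxide is carried through base, since the stereocentre is set late by a catalyst on an achiral precursor; and no ring is opened only to be closed again.

Key step: step 4

Assumption: compounds 1, 4 and 8 are taken as commercial.
Assumption: the sense of induction of the chiral ruthenium–carbene catalyst on this substrate is not known in advance; the (R,R) ligand (SINpEt = 1,3-bis[(1R)-1-(naphthalen-1-yl)ethyl]-4,5-dihydroimidazol-2-ylidene) is written for addition of H2 to the Re face of C-2, and its antipode would be used if a test run showed the opposite sense.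

Step 1
Reactants: 1 1-(2,4-dihydroxy-6-methoxyphenyl)ethan-1-one
Product: 2 1-[2-hydroxy-6-methoxy-4-(methoxymethoxy)phenyl]ethan-1-one
Conditions: MOMCl (1.05 equiv), K2CO3 (1.5 equiv), acetone, 0 °C → rt
Reagents that add atoms: chloromethyl methyl ether, COCCl
Why: Williamson ether synthesis (O-alkylation of a phenoxide): the 4-OH, para to the acetyl group, is the more acidic phenol and is not held in the hydrogen bond to the carbonyl oxygen, so it alone should be etherified with one equivalent of reagent, leaving the chelated 2-OH free; no stereocentre is formed.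

Step 2
Reactants: 2 1-[2-hydroxy-6-methoxy-4-(methoxymethoxy)phenyl]ethan-1-one
Product: 3 1-[2-hydroxy-3-iodo-6-methoxy-4-(methoxymethoxy)phenyl]ethan-1-one
Conditions: BnMe3N·ICl2 (1.05 equiv), NaHCO3 (2 equiv), CH2Cl2–MeOH, rt
Reagents that add atoms: benzyltrimethylammonium dichloroiodate, C[N+](C)(C)Cc1ccccc1.Cl[I-]Cl
Why: Electrophilic aromatic substitution (iodination of a phenol): the free 2-OH activates its only open ortho position, C-3, which lies between OH and OMOM and is less hindered than C-5 between OMOM and OMe, and the bicarbonate buffer keeps the MOM ether intact; no stereocentre is formed.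

Step 3
Reactants: 3 1-[2-hydroxy-3-iodo-6-methoxy-4-(methoxymethoxy)phenyl]ethan-1-one; 4 2-methylbut-3-yn-2-ol
Product: 6 1-[2-(2-hydroxypropan-2-yl)-6-methoxy-4-(methoxymethoxy)-1-benzofuran-7-yl]ethan-1-one, via ortho-alkynylphenol 5 (not isolated)
Conditions: PdCl2(PPh3)2 (3 mol %), CuI (6 mol %), Et3N (3 equiv), DMF, 70 °C
Reagents that add atoms: none
Why: Sonogashira coupling followed in the same flask by copper- and base-promoted 5-endo-dig hydroalkoxylation of the alkyne (cycloisomerisation of an ortho-alkynylphenol), in which only the 2-OH is free beside the alkyne because the 4-oxygen is a MOM ether, so that only the 7-acetylbenzofuran can form, and the alkyne brings in the complete five-carbon unit with its tertiary alcohol; no stereocentre is formed.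

Step 4
Reactants: 6 1-[2-(2-hydroxypropan-2-yl)-6-methoxy-4-(methoxymethoxy)-1-benzofuran-7-yl]ethan-1-one
Product: 7 1-[(2S)-2-(2-hydroxypropan-2-yl)-6-methoxy-4-(methoxymethoxy)-2,3-dihydro-1-benzofuran-7-yl]ethan-1-one
Conditions: [Ru(cod)(2-methylallyl)2] (5 mol %), (R,R)-SINpEt·HBF4 (10 mol %), KOt-Bu (15 mol %), n-hexane, 70 °C; then 6, toluene–n-hexane, H2 (40 bar), 30 °C
Reagents that add atoms: none
Why: A ruthenium hydride carrying two chiral N-heterocyclic carbene ligands should bind the C2=C3 bond of the furan ring, the least aromatic and most alkene-like part of the benzofuran (an enol ether conjugated to ring A), insert it and release the product by hydrogenolysis, so that both hydrogens arrive on the same face. The closest known reaction type is the ruthenium–carbene-catalysed enantioselective hydrogenation of 2-substituted benzofurans to 2,3-dihydrobenzofurans. No ring is closed in this step; the furan ring made in step 3 is converted into the dihydrofuran ring of the core. The new stereocentre C-2 is set by the catalyst alone, since the substrate is flat and achiral: addition of hydrogen to the Re face of C-2 gives 2S, and the C-3 methylene formed at the same time is not a stereocentre. The step needs the furan C=C bond to react in preference to ring A and to the acetyl carbonyl; ring A keeps its full benzene aromaticity, and the carbonyl is shielded on both sides by the 6-methoxy group and O-1 and twisted out of the ring plane. The medium is neutral and aprotic, so the benzofuran-2-yl carbinol should not ionise and the MOM ether should be safe.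

Step 5
Reactants: 7 1-[(2S)-2-(2-hydroxypropan-2-yl)-6-methoxy-4-(methoxymethoxy)-2,3-dihydro-1-benzofuran-7-yl]ethan-1-one; 8 4-(methoxymethoxy)benzaldehyde
Product: 10 (2E)-1-[(2S)-2-(2-hydroxypropan-2-yl)-6-methoxy-4-(methoxymethoxy)-2,3-dihydro-1-benzofuran-7-yl]-3-[4-(methoxymethoxy)phenyl]prop-2-en-1-one, via aldol adduct 9 (not isolated)
Conditions: KOH (5 equiv), MeOH–H2O, 0 → 45 °C
Reagents that add atoms: none
Why: Claisen–Schmidt condensation (crossed aldol addition then E1cB dehydration): the aldehyde has no α-hydrogen and the methyl ketone is the only enolisable partner, the conjugated E-enone is the thermodynamic product, the MOM ethers and the tertiary alcohol are inert to hydroxide, and C-2 bears no acidic hydrogen, so its configuration is untouched.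

Step 6
Reactants: 10 (2E)-1-[(2S)-2-(2-hydroxypropan-2-yl)-6-methoxy-4-(methoxymethoxy)-2,3-dihydro-1-benzofuran-7-yl]-3-[4-(methoxymethoxy)phenyl]prop-2-en-1-one
Product: 11 (2E)-1-[(2S)-4-hydroxy-2-(2-hydroxypropan-2-yl)-6-methoxy-2,3-dihydro-1-benzofuran-7-yl]-3-(4-hydroxyphenyl)prop-2-en-1-one
Conditions: HCl (ca. 1 M), MeOH, rt → 40 °C; then aq. NaHCO3
Reagents that add atoms: none
Why: Acid-catalysed acetal exchange with methanol should remove both aryl MOM ethers as dimethoxymethane far faster than the tertiary alcohol, which is deactivated by the adjacent C-2 oxygen, can ionise, and because both positions ortho to the ketone are etherified (OMe and O-1) the chalcone cannot cyclise to a flavanone; C-2 is not affected.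

Compound list
1 | 1-(2,4-dihydroxy-6-methoxyphenyl)ethan-1-one | CC(=O)c1c(O)cc(O)cc1OC | starting material
2 | 1-[2-hydroxy-6-methoxy-4-(methoxymethoxy)phenyl]ethan-1-one | CC(=O)c1c(O)cc(OCOC)cc1OC | intermediate
3 | 1-[2-hydroxy-3-iodo-6-methoxy-4-(methoxymethoxy)phenyl]ethan-1-one | CC(=O)c1c(O)c(I)c(OCOC)cc1OC | intermediate
4 | 2-methylbut-3-yn-2-ol | CC(C)(O)C#C | starting material
5 | 1-[2-hydroxy-3-(3-hydroxy-3-methylbut-1-yn-1-yl)-6-methoxy-4-(methoxymethoxy)phenyl]ethan-1-one | CC(=O)c1c(O)c(C#CC(C)(C)O)c(OCOC)cc1OC | intermediate
6 | 1-[2-(2-hydroxypropan-2-yl)-6-methoxy-4-(methoxymethoxy)-1-benzofuran-7-yl]ethan-1-one | CC(=O)c1c(OC)cc(OCOC)c2cc(C(C)(C)O)oc12 | intermediate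
7 | 1-[(2S)-2-(2-hydroxypropan-2-yl)-6-methoxy-4-(methoxymethoxy)-2,3-dihydro-1-benzofuran-7-yl]ethan-1-one | COc1cc(OCOC)c2c(c1C(C)=O)O[C@H](C(C)(C)O)C2 | intermediate
8 | 4-(methoxymethoxy)benzaldehyde | COCOc1ccc(C=O)cc1 | starting material
9 | 3-hydroxy-1-[(2S)-2-(2-hydroxypropan-2-yl)-6-methoxy-4-(methoxymethoxy)-2,3-dihydro-1-benzofuran-7-yl]-3-[4-(methoxymethoxy)phenyl]propan-1-one (both epimers at the chain carbinol carbon) | COc1cc(OCOC)c2c(c1C(=O)CC(O)c1ccc(OCOC)cc1)O[C@H](C(C)(C)O)C2 | intermediate
10 | (2E)-1-[(2S)-2-(2-hydroxypropan-2-yl)-6-methoxy-4-(methoxymethoxy)-2,3-dihydro-1-benzofuran-7-yl]-3-[4-(methoxymethoxy)phenyl]prop-2-en-1-one | COc1cc(OCOC)c2c(c1C(=O)/C=C/c1ccc(OCOC)cc1)O[C@H](C(C)(C)O)C2 | intermediate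
11 | (2E)-1-[(2S)-4-hydroxy-2-(2-hydroxypropan-2-yl)-6-methoxy-2,3-dihydro-1-benzofuran-7-yl]-3-(4-hydroxyphenyl)prop-2-en-1-one | COc1cc(O)c2c(c1C(=O)/C=C/c1ccc(O)cc1)O[C@H](C(C)(C)O)C2 | target

Total step count: 6. Longest linear sequence: 6 steps (1 → 11).

Steps most likely to fail

Step 4. The catalyst may discriminate poorly between the two faces of C2=C3 because C-2 carries a bulky tertiary carbinol. Turnover may be slow because the hydroxyl and acetyl oxygens bind ruthenium, or hydride may be transferred to the acetyl carbonyl. The fallback sets out from iodophenol 3 and comes back to the route at 7, by-passing steps 3 and 4. Compound 3 would be annulated with isoprene under zerovalent palladium catalysis (Pd2(dba)3, a chiral sulfinamide–phosphine ligand, K2CO3, toluene, 80 °C). Heck insertion of the aryl–palladium bond at the unsubstituted vinyl terminus gives a π-allyl complex, and the phenoxide closes it at the internal carbon in an enantio-determining Tsuji–Trost etherification. This should give 1-[(2S)-6-methoxy-4-(methoxymethoxy)-2-(prop-1-en-2-yl)-2,3-dihydro-1-benzofuran-7-yl]ethan-1-one F1. Mukaiyama hydration (Co(acac)2, PhSiH3, O2, i-PrOH–THF, rt) would then turn the isopropenyl group into the tertiary alcohol of 7 without touching C-2.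

Step 2. Iodine may enter C-5, para to the free phenol, or both open positions. The fallback sets out from 1 and comes back at 3, with the order of the first two operations inverted. Iodination of the unprotected resorcinol 1 in aqueous ammonia (I2, KI, rt) should occur at the carbon flanked by both hydroxyl groups, as in the iodination of resorcinol itself. This would give 1-(2,4-dihydroxy-3-iodo-6-methoxyphenyl)ethan-1-one F2. Selective etherification of its non-chelated 4-OH (MOMCl, K2CO3, acetone) would then give 3.

Step 5. Enolisation and addition of the doubly ortho-substituted, electron-rich methyl ketone may be slow, so that Cannizzaro disproportionation of the aldehyde and conjugate addition of methoxide to the enone take over. The fallback sets out from 7 and comes back at 10; it forms the Cβ–aryl bond instead of the Cα=Cβ bond. α-Methylenation of 7 (paraformaldehyde, i-Pr2NH·CF3CO2H, THF, reflux; Mannich reaction then loss of the amine) would give 1-[(2S)-2-(2-hydroxypropan-2-yl)-6-methoxy-4-(methoxymethoxy)-2,3-dihydro-1-benzofuran-7-yl]prop-2-en-1-one F3. A Heck reaction of F3 with 1-iodo-4-(methoxymethoxy)benzene (Pd(OAc)2, Et3N, MeCN, 80 °C) would then give the E-enone 10.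

Further compounds
F1 | step 4 | 1-[(2S)-6-methoxy-4-(methoxymethoxy)-2-(prop-1-en-2-yl)-2,3-dihydro-1-benzofuran-7-yl]ethan-1-one | COc1cc(OCOC)c2c(c1C(C)=O)O[C@H](C(C)=C)C2
F2 | step 2 | 1-(2,4-dihydroxy-3-iodo-6-methoxyphenyl)ethan-1-one | CC(=O)c1c(O)c(I)c(O)cc1OC
F3 | step 5 | 1-[(2S)-2-(2-hydroxypropan-2-yl)-6-methoxy-4-(methoxymethoxy)-2,3-dihydro-1-benzofuran-7-yl]prop-2-en-1-one | COc1cc(OCOC)c2c(c1C(=O)C=C)O[C@H](C(C)(C)O)C2
A1 | direct plan | 4-methoxy-6-methyl-2H-pyran-2-one | COC1=CC(=O)OC(C)=C1
A2 | direct plan | prenyl bromide (1-bromo-3-methylbut-2-ene) | CC(C)=CCBr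
A3 | direct plan | 6-{2-[(2R)-3,3-dimethyloxiran-2-yl]ethyl}-4-methoxy-2H-pyran-2-one | COC1=CC(=O)OC(CC[C@H]2OC2(C)C)=C1
A4 | direct plan | methyl (2E)-7-[(2R)-3,3-dimethyloxiran-2-yl]-3-methoxy-5-oxohept-2-enoate | COC(=O)/C=C(/OC)CC(=O)CC[C@H]1OC1(C)C
A5 | direct plan | (E)-4-acetoxycinnamoyl chloride | CC(=O)Oc1ccc(/C=C/C(=O)Cl)cc1
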